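The decalin of the target is a farnesyl chain in disguise: rings A and B, the C4–C5 and C9–C10 bonds, the methyl groups on C5 and C9, the hydrogen on C10, the C8 stereocentre and the C4 methylene follow from one proton-triggered bicyclization of a 2E,6E-farnesyl arene and four 1,2-shifts. The route joins 1,2,4,5-tetramethoxybenzene to farnesyl bromide, lets an evolved class two terpene cyclase fold the chain chair–boat and set both rings with all four stereocentres (C5, C8, C9, C10) in a single operation, and unmasks the arene as the hydroxy methoxy quinone. The precursor is the symmetric, O-methylated farnesyl arene, whose blocked ortho positions keep the ring a spectator.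

Key step: step 2

Remarks on the chemistry
- Numbering and faces: terpenoid numbering is used for the decalin and, by mapping, for the chain. Ring A is C1–C5 with C10, ring B is C5–C10, C11 is the methylene carbon on C4, and C15 is the benzylic CH2 on C9. α/β refer to the usual drawing (ring A on the left, C10 at the top of the fusion bond). In 5, 6 and 8 the C5 methyl, the C10 hydrogen, the C8 methyl and C15 lie on the α face and the C9 methyl on the β face (cis-fused; 5R,8R,9R,10S).
- Structure check: precursor 4 (2E,6E; chain on the ring carbon flanked by two methoxy groups) and product 5 were re-derived from the target SMILES, and no correction was needed.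
- Precursor design: the tetramethyl ether is kept on purpose. A free hydroxyl ortho to the chain would capture the C8 cation as a chromane, and the symmetric ring makes both the lithiation and the later oxidation free of regiochemical choice.
- Assumption: a cyclase with the required fold and termination can be evolved (screening on 4) from a cis-clerodane-forming class two diterpene cyclase whose basic diphosphate-binding residues are exchanged for apolar ones to seat the tetramethoxyphenyl group.

Step 1
Reactants: 1 1,2,4,5-tetramethoxybenzene; 2 (2E,6E)-farnesyl bromide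
Product: 4 1,2,4,5-tetramethoxy-3-[(2E,6E)-3,7,11-trimethyldodeca-2,6,10-trien-1-yl]benzene, via aryllithium 3 (not isolated)
Conditions: n-BuLi (1.1 equiv), THF, 0 °C, 1 h; then 2, −78 °C to rt
Reagents that add atoms: none
Why: Directed ortho-metalation at the ring C–H flanked by two methoxy groups, then SN2 alkylation of the primary allylic bromide, which leaves the 2E and 6E alkenes untouched; no stereocentre is formed.

Step 2
Reactants: 4 1,2,4,5-tetramethoxy-3-[(2E,6E)-3,7,11-trimethyldodeca-2,6,10-trien-1-yl]benzene
Product: 5 1,2,4,5-tetramethoxy-3-{[(1R,2R,4aR,8aS)-1,2,4a-trimethyl-5-methylidene-decahydronaphthalen-1-yl]methyl}benzene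
Conditions: evolved class two terpene cyclase variant (E. coli whole cells), HEPES buffer pH 7.0, 2-hydroxypropyl-β-cyclodextrin, 30 °C, 24–48 h
Reagents that add atoms: none
Why: Proposed new method: the DxDD aspartic acid of the cyclase protonates C3 of the terminal alkene, the C4 cation is captured by the C5=C10 alkene and the C10 cation by the C9=C8 alkene (two anti additions that form C4–C5 and C9–C10), and the bicyclic C8 cation is then relayed by four suprafacial 1,2-shifts (H from C9 to C8, CH3 from C10 to C9, H from C5 to C10, CH3 from C4 to C5) until a base in the site takes a proton from the methyl left on C4. The closest known reaction types are the same bicyclization and four-shift cascade that clerodane-forming class two diterpene cyclases run on geranylgeranyl diphosphate and the unrearranged bicyclization of farnesyl arenes by squalene–hopene cyclase variants; what is untested is a rearranging cyclase that accepts a neutral, aryl-terminated C15 chain. Ring A closes 6-endo-trig through a chair and ring B 6-endo-trig through a boat. C10 is set by anti addition across the 6E alkene; the boat of ring B puts the C9 hydrogen on the face of the C10 methyl, so C8 receives hydrogen and C9 receives methyl on that (β) face, C10 receives hydrogen on the α face, and C5 receives the α methyl of C4 on the face the hydride left, which gives the cis fusion; the absolute sense follows from the one enantiomeric fold that the chiral pocket admits. The step needs initiation only at the terminal alkene, no quench of the C8, C9, C10 and C5 cations, and proton loss only from the C4 methyl: the 2E,6E geometry, the lack of any hydroxyl group and the methoxy groups on both ring positions ortho to C15 (the only ring carbons a C8 cation could reach) secure the substrate side, while the order of shifts and the final deprotonation rest on the shape of the evolved site.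

Step 3
Reactants: 5 1,2,4,5-tetramethoxy-3-{[(1R,2R,4aR,8aS)-1,2,4a-trimethyl-5-methylidene-decahydronaphthalen-1-yl]methyl}benzene
Product: 6 2,5-dimethoxy-3-{[(1R,2R,4aR,8aS)-1,2,4a-trimethyl-5-methylidene-decahydronaphthalen-1-yl]methyl}cyclohexa-2,5-diene-1,4-dione
Conditions: (NH4)2Ce(NO3)6 (2.5 equiv), MeCN/H2O (2:1), 0 °C, 15 min
Reagents that add atoms: water, O
Why: Oxidative demethylation of a para-dimethoxyarene by single-electron oxidation with tetravalent cerium; either para pair of methoxy groups gives the same 2,5-dimethoxyquinone because the ring is symmetric, and the isolated C4 methylene and the four stereocentres should not be touched in a short reaction at 0 °C.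

Step 4
Reactants: 6 2,5-dimethoxy-3-{[(1R,2R,4aR,8aS)-1,2,4a-trimethyl-5-methylidene-decahydronaphthalen-1-yl]methyl}cyclohexa-2,5-diene-1,4-dione
Product: 8 2-hydroxy-5-methoxy-3-{[(1R,2R,4aR,8aS)-1,2,4a-trimethyl-5-methylidene-decahydronaphthalen-1-yl]methyl}cyclohexa-2,5-diene-1,4-dione (CID71726091), via potassium quinonolate 7 (not isolated)
Conditions: KOH (2 M aq.), MeOH, rt; then 1 M HCl
Reagents that add atoms: potassium hydroxide, [K+].[OH-]
Why: Addition–elimination hydrolysis of a vinylogous ester; the methoxy group next to C15 is twisted out of conjugation by the side chain and should be displaced first, the vinylogous carboxylate 7 resists a second attack, and no stereocentre is involved.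

Compound list
1 | 1,2,4,5-tetramethoxybenzene | COc1cc(OC)c(OC)cc1OC | starting material
2 | (2E,6E)-farnesyl bromide | CC(C)=CCC/C(C)=C/CC/C(C)=C/CBr | starting material
3 | (2,3,5,6-tetramethoxyphenyl)lithium | [Li]c1c(OC)c(OC)cc(OC)c1OC | intermediate
4 | 1,2,4,5-tetramethoxy-3-[(2E,6E)-3,7,11-trimethyldodeca-2,6,10-trien-1-yl]benzene | CC(C)=CCC/C(C)=C/CC/C(C)=C/Cc1c(OC)c(OC)cc(OC)c1OC | intermediate
5 | 1,2,4,5-tetramethoxy-3-{[(1R,2R,4aR,8aS)-1,2,4a-trimethyl-5-methylidene-decahydronaphthalen-1-yl]methyl}benzene (cis-decalin) | C=C1CCC[C@H]2[C@](C)(Cc3c(OC)c(OC)cc(OC)c3OC)[C@H](C)CC[C@@]12C | intermediate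
6 | 2,5-dimethoxy-3-{[(1R,2R,4aR,8aS)-1,2,4a-trimethyl-5-methylidene-decahydronaphthalen-1-yl]methyl}cyclohexa-2,5-diene-1,4-dione | C=C1CCC[C@H]2[C@](C)(CC3=C(OC)C(=O)C=C(OC)C3=O)[C@H](C)CC[C@@]12C | intermediate
7 | potassium salt of 8 (quinonolate at the oxygen next to the side chain) | C=C1CCC[C@H]2[C@](C)(CC3=C([O-])C(=O)C=C(OC)C3=O)[C@H](C)CC[C@@]12C.[K+] | intermediate
8 | 2-hydroxy-5-methoxy-3-{[(1R,2R,4aR,8aS)-1,2,4a-trimethyl-5-methylidene-decahydronaphthalen-1-yl]methyl}cyclohexa-2,5-diene-1,4-dione | C=C1CCC[C@H]2[C@](C)(CC3=C(O)C(=O)C=C(OC)C3=O)[C@H](C)CC[C@@]12C | target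

Total step count: 4. Longest linear sequence: 4 steps (1 → 4 → 5 → 6 → 8).

Steps most likely to fail

(a) Step 2 (Proposed new method). The cascade may end early by proton loss or water capture at the C8, C9 or C10 cation, the chain may fold chair–chair, or the last proton may be lost from C3 instead of the C4 methyl. The fallback uses known chemistry, sets out from 1 and comes back at 5.
- Arene fragment: 1 is lithiated as in step 1 and quenched with paraformaldehyde to give (2,3,5,6-tetramethoxyphenyl)methanol F1, which PBr3 (Et2O, 0 °C) converts into the benzylic bromide F2.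
- Ring B, first part: commercial 5-methylcyclohexane-1,3-dione is C-methylated (MeI, aq. NaOH) to 2,5-dimethylcyclohexane-1,3-dione F3 and converted (EtOH, TsOH, toluene, water removal) into the racemic ethyl enol ether F4. This is resolved by preparative chromatography on a chiral stationary phase to the (R)-enol ether F5.
- Ring B, quaternary centre: two kinetic alkylations at C6 (LiN(i-Pr)2, THF, −78 °C) follow. F2 gives the trans-benzylated vinylogous ester F6. MeI, which should enter anti to the pseudoaxial C5 methyl, then gives the quaternary vinylogous ester F7 with the arylmethyl group cis to that methyl (the later C9/C8 relationship).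
- Enone: a Stork–Danheiser transposition (LiAlH4 to the allylic alcohol F8, then 1 M HCl) gives the enone F9.
- Ring A: the Grignard reagent F10 is made from commercial (5-chloropent-1-yn-1-yl)trimethylsilane and Mg. Its copper-catalysed conjugate addition (CuBr·SMe2, THF, −78 °C) should occur trans to the ring methyl on the stereocentre and set the later C10. The enolate is trapped with i-Pr3SiOSO2CF3 as the silyl enol ether F11.
- Ring closure: K2CO3 in MeOH frees the terminal alkyne F12. A gold-catalysed Conia-ene-type 6-exo-dig cyclization (Ph3PAuCl/AgBF4, toluene/MeOH) closes ring A on the face of the tether and gives the cis-fused ketone F13, with the C5 methyl and the C4 methylene in place.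
- Return: Wolff–Kishner reduction (N2H4·H2O, KOH, diethylene glycol, 190 °C) removes the C6 carbonyl and gives 5.

(b) Step 4. Hydroxide may attack the other methoxy group or both. The fallback sets out from 6 and comes back at 8. Both methoxy groups are hydrolysed on purpose (excess NaOH, aq. dioxane, 60 °C; then HCl) to the dihydroxyquinone F14. A vinylogous Fischer esterification (MeOH, catalytic pyridinium p-toluenesulfonate, 40 °C) then methylates only the unhindered hydroxyl next to the ring hydrogen and gives 8.

(c) Step 3. The acidic oxidant may move the C4 methylene into ring A or over-oxidise the side chain. The fallback sets out from 5 and comes back at 6. One methyl ether is cleaved with NaSEt (DMF, 120 °C) to the trimethoxyphenol F15 (hydroxyl beside the side chain) and/or its regioisomer F16. Each carries a methoxy group para to the hydroxyl and should be oxidised by PhI(OAc)2 in MeCN/H2O at 0 °C, without strong acid, to the same quinone 6.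

Further compounds
F1 | step 2 | (2,3,5,6-tetramethoxyphenyl)methanol | OCc1c(OC)c(OC)cc(OC)c1OC
F2 | step 2 | 3-(bromomethyl)-1,2,4,5-tetramethoxybenzene | BrCc1c(OC)c(OC)cc(OC)c1OC
F3 | step 2 | 2,5-dimethylcyclohexane-1,3-dione | CC1CC(=O)C(C)C(=O)C1
F4 | step 2 | racemic 3-ethoxy-2,5-dimethylcyclohex-2-en-1-one | CCOC1=C(C)C(=O)CC(C)C1
F5 | step 2 | (R)-3-ethoxy-2,5-dimethylcyclohex-2-en-1-one | CCOC1=C(C)C(=O)C[C@H](C)C1
F6 | step 2 | (5R,6S)-3-ethoxy-2,5-dimethyl-6-[(2,3,5,6-tetramethoxyphenyl)methyl]cyclohex-2-en-1-one | CCOC1=C(C)C(=O)[C@@H](Cc2c(OC)c(OC)cc(OC)c2OC)[C@H](C)C1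
F7 | step 2 | (5R,6R)-3-ethoxy-2,5,6-trimethyl-6-[(2,3,5,6-tetramethoxyphenyl)methyl]cyclohex-2-en-1-one | CCOC1=C(C)C(=O)[C@](C)(Cc2c(OC)c(OC)cc(OC)c2OC)[C@H](C)C1
F8 | step 2 | allylic alcohol from 1,2-reduction of F7 (carbinol epimers) | CCOC1=C(C)C(O)[C@](C)(Cc2c(OC)c(OC)cc(OC)c2OC)[C@H](C)C1
F9 | step 2 | (4R,5R)-2,4,5-trimethyl-4-[(2,3,5,6-tetramethoxyphenyl)methyl]cyclohex-2-en-1-one | CC1=C[C@](C)(Cc2c(OC)c(OC)cc(OC)c2OC)[C@H](C)CC1=O
F10 | step 2 | [5-(trimethylsilyl)pent-4-yn-1-yl]magnesium chloride | C[Si](C)(C)C#CCCC[Mg]Cl
F11 | step 2 | triisopropylsilyl enol ether of the conjugate adduct of F9 (silylalkynyl chain trans to the later C8 methyl) | C[Si](C)(C)C#CCCC[C@H]1[C@](C)(Cc2c(OC)c(OC)cc(OC)c2OC)[C@H](C)CC(O[Si](C(C)C)(C(C)C)C(C)C)=C1C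
F12 | step 2 | terminal alkyne from F11 (silyl enol ether retained) | C#CCCC[C@H]1[C@](C)(Cc2c(OC)c(OC)cc(OC)c2OC)[C@H](C)CC(O[Si](C(C)C)(C(C)C)C(C)C)=C1C
F13 | step 2 | 6-oxo derivative of 5 (cis-fused decalin-6-one with C4 methylene) | C=C1CCC[C@H]2[C@](C)(Cc3c(OC)c(OC)cc(OC)c3OC)[C@H](C)CC(=O)[C@@]12C
F14 | step 4 | 2,5-dihydroxy-3-{[(1R,2R,4aR,8aS)-1,2,4a-trimethyl-5-methylidene-decahydronaphthalen-1-yl]methyl}cyclohexa-2,5-diene-1,4-dione | C=C1CCC[C@H]2[C@](C)(CC3=C(O)C(=O)C=C(O)C3=O)[C@H](C)CC[C@@]12C
F15 | step 3 | 3,4,6-trimethoxy-2-{[(1R,2R,4aR,8aS)-1,2,4a-trimethyl-5-methylidene-decahydronaphthalen-1-yl]methyl}phenol | C=C1CCC[C@H]2[C@](C)(Cc3c(O)c(OC)cc(OC)c3OC)[C@H](C)CC[C@@]12C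
F16 | step 3 | 2,4,5-trimethoxy-3-{[(1R,2R,4aR,8aS)-1,2,4a-trimethyl-5-methylidene-decahydronaphthalen-1-yl]methyl}phenol | C=C1CCC[C@H]2[C@](C)(Cc3c(OC)c(O)cc(OC)c3OC)[C@H](C)CC[C@@]12C
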